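**Retrosynthetic overview**

1. Target 25 ⇐ NAP removal, C2 oxidation, O1→O7 benzoyl shift and CHO reduction ⇐ aldehyde 20.
2. 20 ⇐ Claisen [3,3] shift (C1–C2 bond; the cyclohexene closes as the pyran opens) ⇐ C5-vinyl 2-benzoyloxyglycal 19. The strategy rests on the quaternary carbinol C1, which carries the exocyclic carbon C7 and lies two ring atoms from the C3=C4 double bond: C7(O)–C1–C2–C3=C4 is a γ,δ-unsaturated carbonyl pattern.
3. 19 ⇐ HBr loss from the glycosyl bromide of L-gulo-hept-6-enopyranose 16, whose pyran ring (ring 1, step 6) is made by oxidative lactonisation of diol 11; the cyclohexene (ring 2) follows in step 11.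
4. 11 ⇐ chelation-controlled vinyl Grignard addition to the 2-O-NAP-3,4-O-isopropylidene-D-arabinopyranose 9 ⇐ D-arabinose. C2 and C3 of arabinose become C5 and C6; the Grignard carbinol becomes C4 and controls C1.

Key step: step 11

Numbering: carbocycle C1 (quaternary carbinol bearing C7H2OBz), C2 (C=O), C3=C4, C5 (CHOH), C6 (CHOBz). Sugar C2, C3, C4, C5, C6, C7 and C1 of the hept-6-enopyranoses correspond to C1, C6, C5, C4, C3, C2 and C7.

Remark on the chemistry: O5 is carried as a 2-naphthylmethyl (NAP) ether. The vinyl-bearing stereocentre is set by magnesium chelation to this oxygen, and NAP comes off oxidatively at the end without base. The configuration at sugar C2 is lost in the glycal, so the cis-3,4-diol of D-arabinose can supply both benzoylated oxygens.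

**Route**

Step 1
Reactants: 1 D-arabinose; 2 allyl alcohol
Product: 3 allyl β-D-arabinopyranoside
Conditions: allyl alcohol (solvent), Amberlite IR-120 (H+) resin, 80 °C; crystallisation
Reagents that add atoms: allyl alcohol, C=CCO
Why: Fischer glycosidation under thermodynamic control should give the pyranoside with the axial, 1,2-cis allyloxy group, and the anomeric centre is removed again in step 4.

Step 2
Reactants: 3 allyl β-D-arabinopyranoside; 4 2,2-dimethoxypropane
Product: 5 allyl 3,4-O-isopropylidene-β-D-arabinopyranoside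
Conditions: 2,2-dimethoxypropane, TsOH (cat.), acetone, rt
Reagents that add atoms: 2,2-dimethoxypropane, COC(C)(C)OC
Why: Acid-catalysed transacetalisation takes only the cis-3,4-diol, so O2 is left as the single free hydroxyl.

Step 3
Reactants: 5 allyl 3,4-O-isopropylidene-β-D-arabinopyranoside; 6 2-(bromomethyl)naphthalene
Product: 7 allyl 3,4-O-isopropylidene-2-O-(2-naphthylmethyl)-β-D-arabinopyranoside
Conditions: NaH, 2-(bromomethyl)naphthalene, DMF, 0 °C → rt
Reagents that add atoms: 2-(bromomethyl)naphthalene, BrCc1ccc2ccccc2c1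
Why: Williamson etherification of the only free hydroxyl installs a coordinating ether that is stable to acid and base and can be cleaved with DDQ.

Step 4
Reactants: 7 allyl 3,4-O-isopropylidene-2-O-(2-naphthylmethyl)-β-D-arabinopyranoside
Product: 9 3,4-O-isopropylidene-2-O-(2-naphthylmethyl)-D-arabinopyranose, via prop-1-enyl glycoside 8 (not isolated)
Conditions: [Ir(cod)(PMePh2)2]PF6 (cat., pre-activated with H2), THF, rt; then I2, NaHCO3, THF/H2O, rt
Reagents that add atoms: none
Why: Iridium-catalysed allyl to prop-1-enyl isomerisation followed by iodine-mediated hydrolysis of the enol ether frees the lactol without acid, so the acetonide and the NAP ether should survive.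

Step 5
Reactants: 9 3,4-O-isopropylidene-2-O-(2-naphthylmethyl)-D-arabinopyranose; 10 vinylmagnesium bromide
Product: 11 1,2-dideoxy-5,6-O-isopropylidene-4-O-(2-naphthylmethyl)-D-gluco-hept-1-enitol (3S carbinol)
Conditions: CH2=CHMgBr (3.5 equiv), THF, −78 → 0 °C; aq. NH4Cl
Reagents that add atoms: vinylmagnesium bromide, C=C[Mg]Br
Why: Grignard addition to the aldehyde form of the lactol, in which a five-membered magnesium chelate between the carbonyl oxygen and the NAP ether oxygen should direct attack to give the syn (3S, D-gluco) carbinol, the centre that becomes C4 and later relays to C1; a minor epimer would be removed by chromatography.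

Step 6
Reactants: 11 1,2-dideoxy-5,6-O-isopropylidene-4-O-(2-naphthylmethyl)-D-gluco-hept-1-enitol
Product: 13 6,7-dideoxy-2,3-O-isopropylidene-4-O-(2-naphthylmethyl)-L-gulo-hept-6-enono-1,5-lactone, via pyranose lactol 12 (not isolated)
Conditions: TEMPO (0.2 equiv), PhI(OAc)2 (2.5 equiv), CH2Cl2, rt
Reagents that add atoms: none
Why: TEMPO-mediated oxidative lactonisation oxidises the primary alcohol first; the aldehyde can be trapped only by the allylic hydroxyl (the neighbouring oxygens are blocked), so only the six-membered lactol can form and it is oxidised on to the δ-lactone, and any epimerisation next to the carbonyl is harmless because that centre becomes sp2 in 19.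

Step 7
Reactants: 13 6,7-dideoxy-2,3-O-isopropylidene-4-O-(2-naphthylmethyl)-L-gulo-hept-6-enono-1,5-lactone
Product: 12 6,7-dideoxy-2,3-O-isopropylidene-4-O-(2-naphthylmethyl)-L-gulo-hept-6-enopyranose
Conditions: i-Bu2AlH (1.2 equiv), CH2Cl2, −78 °C; aq. potassium sodium tartrate
Reagents that add atoms: none
Why: Partial reduction of a lactone to the lactol, which stops at the aldehyde level because the tetrahedral aluminate is stable at −78 °C and no ester is yet present.

Step 8
Reactants: 12 6,7-dideoxy-2,3-O-isopropylidene-4-O-(2-naphthylmethyl)-L-gulo-hept-6-enopyranose; 14 benzoyl chloride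
Product: 16 1,2,3-tri-O-benzoyl-6,7-dideoxy-4-O-(2-naphthylmethyl)-L-gulo-hept-6-enopyranose, via free triol 15 (not isolated)
Conditions: AcOH/H2O (4:1), 70 °C; evaporate with toluene; then BzCl (4 equiv), pyridine, DMAP (cat.), 0 °C → rt
Reagents that add atoms: benzoyl chloride, O=C(Cl)c1ccccc1
Why: Acid hydrolysis of the cis-fused acetonide and perbenzoylation; because O4 is an ether the triol can exist only as the pyranose, so exactly O1, O2 and O3 are acylated.

Step 9
Reactants: 16 1,2,3-tri-O-benzoyl-6,7-dideoxy-4-O-(2-naphthylmethyl)-L-gulo-hept-6-enopyranose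
Product: 17 2,3-di-O-benzoyl-6,7-dideoxy-4-O-(2-naphthylmethyl)-L-gulo-hept-6-enopyranose
Conditions: N2H4·AcOH (1.3 equiv), DMF, 40 °C
Reagents that add atoms: none
Why: Selective anomeric deacylation by hydrazinolysis, since the acetal ester is much more electrophilic than the two secondary benzoates.

Step 10
Reactants: 17 2,3-di-O-benzoyl-6,7-dideoxy-4-O-(2-naphthylmethyl)-L-gulo-hept-6-enopyranose
Product: 19 1,5-anhydro-2,3-di-O-benzoyl-6,7-dideoxy-4-O-(2-naphthylmethyl)-L-xylo-hept-1,6-dienitol, via glycosyl bromide 18 (not isolated)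
Conditions: PPh3 (1.3 equiv), CBr4 (1.3 equiv), CH2Cl2, 0 °C → rt; then DBU (2.5 equiv), rt
Reagents that add atoms: none
Why: Appel bromination gives the axial glycosyl bromide under neutral conditions (the NAP ether would not tolerate HBr), and E2 elimination of the antiperiplanar axial H2 with DBU is the standard route to a 2-acyloxyglycal.

Step 11
Reactants: 19 1,5-anhydro-2,3-di-O-benzoyl-6,7-dideoxy-4-O-(2-naphthylmethyl)-L-xylo-hept-1,6-dienitol
Product: 20 (1S,5R,6S)-1-formyl-5-(2-naphthylmethoxy)cyclohex-3-ene-1,6-diyl dibenzoate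
Conditions: o-dichlorobenzene (0.02 M, degassed), 2,6-di-tert-butyl-4-methylpyridine (0.2 equiv), base-washed sealed tube, 200–220 °C
Reagents that add atoms: none
Why: The allyl vinyl ether embedded in 19 (C7=C1–O–C4–C3=C2) should undergo a concerted, suprafacial [3,3]-sigmatropic (Claisen) shift in which C1 bonds to the vinyl terminus C2 while the ring O–C4 bond breaks, so that C7 becomes the aldehyde and the new C3=C4 alkene is cis; carbonyl formation makes the step irreversible. The closest known reaction type is the thermal Claisen ring contraction of 2-vinyl-3,4-dihydro-2H-pyrans and C5-vinyl glycals to cyclohex-3-ene-1-carbaldehydes. The cyclohexene closes by intramolecular C1–C2 bond formation through a boat-like six-membered transition state in which the pseudoaxial vinyl group is folded over the enol ether, the carbocycle forming as the pyran opens. The only new stereocentre, C1, is set by chirality transfer from C4: C2 can reach only the face of C1 on which the vinyl group stands (cis to O5, trans to the C6 benzoate), which gives the 1S aldehyde, and C5 and C6 are not touched. The step needs chemoselectivity over the thermal 1,3-shift of the allylic C6 benzoate and over acid-triggered allylic ionisation; in the reactive half-chair the vinyl group is pseudoaxial and both oxygen substituents are pseudoequatorial, so the C6–O bond is poorly aligned with the enol ether π system, and the hindered pyridine keeps the medium acid-free. Because the rearrangement is neutral and needs no enolate, there is no path for base-induced loss of the benzoate β to the new carbonyl.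

Step 12
Reactants: 20 (1S,5R,6S)-1-formyl-5-(2-naphthylmethoxy)cyclohex-3-ene-1,6-diyl dibenzoate
Product: 22 [(1R,5R,6S)-6-(benzoyloxy)-1-hydroxy-5-(2-naphthylmethoxy)cyclohex-3-en-1-yl]methyl benzoate, via primary alcohol 21 (not isolated)
Conditions: NaBH4, THF/MeOH (9:1), −20 °C; then Et3N, rt
Reagents that add atoms: none
Why: Borohydride reduction of the aldehyde followed by base-mediated 1,2-acyl migration through a five-membered orthoester intermediate, driven by the exchange of a tertiary ester for a primary one.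

Step 13
Reactants: 22 [(1R,5R,6S)-6-(benzoyloxy)-1-hydroxy-5-(2-naphthylmethoxy)cyclohex-3-en-1-yl]methyl benzoate
Product: 23 [(1S,5R,6S)-6-(benzoyloxy)-1,2-dihydroxy-5-(2-naphthylmethoxy)cyclohex-3-en-1-yl]methyl benzoate (C2 epimers)
Conditions: SeO2 (1.5 equiv), 1,4-dioxane, 80 °C
Reagents that add atoms: selenium dioxide, O=[Se]=O
Why: Riley allylic oxidation (ene reaction, then [2,3] shift) returns the double bond to C3=C4 and should deliver oxygen to the C2 methylene, because the other allylic hydrogen sits on a methine that is deactivated by its geminal ether oxygen; the C2 configuration is irrelevant.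

Step 14
Reactants: 23 [(1S,5R,6S)-6-(benzoyloxy)-1,2-dihydroxy-5-(2-naphthylmethoxy)cyclohex-3-en-1-yl]methyl benzoate
Product: 24 [(1R,5R,6S)-6-(benzoyloxy)-1-hydroxy-5-(2-naphthylmethoxy)-2-oxocyclohex-3-en-1-yl]methyl benzoate
Conditions: Dess–Martin periodinane (1.3 equiv), CH2Cl2, 0 °C → rt
Reagents that add atoms: none
Why: Dess–Martin oxidation converts the secondary allylic alcohol into the enone under near-neutral conditions, and the tertiary C1 hydroxyl cannot be oxidised.

Step 15
Reactants: 24 [(1R,5R,6S)-6-(benzoyloxy)-1-hydroxy-5-(2-naphthylmethoxy)-2-oxocyclohex-3-en-1-yl]methyl benzoate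
Product: 25 [(1R,5R,6S)-6-(benzoyloxy)-1,5-dihydroxy-2-oxocyclohex-3-en-1-yl]methyl benzoate (CNP0212960.1)
Conditions: DDQ (2 equiv), CH2Cl2/pH 7 phosphate buffer (10:1), rt
Reagents that add atoms: none
Why: Oxidative cleavage of the naphthylmethyl ether by DDQ (benzylic hydride abstraction, then hydrolysis) is neutral, so benzoate migration and base-induced elimination or aromatisation of the hydroxy enone are avoided.

**Compound list**

1 | D-arabinose | O=C[C@@H](O)[C@H](O)[C@H](O)CO | starting material
2 | allyl alcohol | C=CCO | starting material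
3 | allyl β-D-arabinopyranoside | C=CCO[C@@H]1OC[C@@H](O)[C@@H](O)[C@@H]1O | intermediate
4 | 2,2-dimethoxypropane | COC(C)(C)OC | starting material
5 | allyl 3,4-O-isopropylidene-β-D-arabinopyranoside | C=CCO[C@@H]1OC[C@H]2OC(C)(C)O[C@H]2[C@@H]1O | intermediate
6 | 2-(bromomethyl)naphthalene | BrCc1ccc2ccccc2c1 | starting material
7 | allyl 3,4-O-isopropylidene-2-O-(2-naphthylmethyl)-β-D-arabinopyranoside | C=CCO[C@@H]1OC[C@H]2OC(C)(C)O[C@H]2[C@@H]1OCc1ccc2ccccc2c1 | intermediate
8 | (E)-prop-1-enyl 3,4-O-isopropylidene-2-O-(2-naphthylmethyl)-β-D-arabinopyranoside | C/C=C/O[C@@H]1OC[C@H]2OC(C)(C)O[C@H]2[C@@H]1OCc1ccc2ccccc2c1 | intermediate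
9 | 3,4-O-isopropylidene-2-O-(2-naphthylmethyl)-D-arabinopyranose (anomeric mixture) | OC1OC[C@H]2OC(C)(C)O[C@H]2[C@@H]1OCc1ccc2ccccc2c1 | intermediate
10 | vinylmagnesium bromide | C=C[Mg]Br | starting material
11 | 1,2-dideoxy-5,6-O-isopropylidene-4-O-(2-naphthylmethyl)-D-gluco-hept-1-enitol | C=C[C@H](O)[C@@H](OCc1ccc2ccccc2c1)[C@@H]1OC(C)(C)O[C@@H]1CO | intermediate
12 | 6,7-dideoxy-2,3-O-isopropylidene-4-O-(2-naphthylmethyl)-L-gulo-hept-6-enopyranose (anomeric mixture) | C=C[C@@H]1OC(O)[C@H]2OC(C)(C)O[C@H]2[C@@H]1OCc1ccc2ccccc2c1 | intermediate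
13 | 6,7-dideoxy-2,3-O-isopropylidene-4-O-(2-naphthylmethyl)-L-gulo-hept-6-enono-1,5-lactone | C=C[C@@H]1OC(=O)[C@H]2OC(C)(C)O[C@H]2[C@@H]1OCc1ccc2ccccc2c1 | intermediate
14 | benzoyl chloride | O=C(Cl)c1ccccc1 | starting material
15 | 6,7-dideoxy-4-O-(2-naphthylmethyl)-L-gulo-hept-6-enopyranose (anomeric mixture) | C=C[C@@H]1OC(O)[C@@H](O)[C@@H](O)[C@@H]1OCc1ccc2ccccc2c1 | intermediate
16 | 1,2,3-tri-O-benzoyl-6,7-dideoxy-4-O-(2-naphthylmethyl)-L-gulo-hept-6-enopyranose (anomeric mixture) | C=C[C@@H]1OC(OC(=O)c2ccccc2)[C@@H](OC(=O)c2ccccc2)[C@@H](OC(=O)c2ccccc2)[C@@H]1OCc1ccc2ccccc2c1 | intermediate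
17 | 2,3-di-O-benzoyl-6,7-dideoxy-4-O-(2-naphthylmethyl)-L-gulo-hept-6-enopyranose (anomeric mixture) | C=C[C@@H]1OC(O)[C@@H](OC(=O)c2ccccc2)[C@@H](OC(=O)c2ccccc2)[C@@H]1OCc1ccc2ccccc2c1 | intermediate
18 | 2,3-di-O-benzoyl-6,7-dideoxy-4-O-(2-naphthylmethyl)-α-L-gulo-hept-6-enopyranosyl bromide | C=C[C@@H]1O[C@@H](Br)[C@@H](OC(=O)c2ccccc2)[C@@H](OC(=O)c2ccccc2)[C@@H]1OCc1ccc2ccccc2c1 | intermediate
19 | 1,5-anhydro-2,3-di-O-benzoyl-6,7-dideoxy-4-O-(2-naphthylmethyl)-L-xylo-hept-1,6-dienitol | C=C[C@@H]1OC=C(OC(=O)c2ccccc2)[C@@H](OC(=O)c2ccccc2)[C@@H]1OCc1ccc2ccccc2c1 | intermediate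
20 | (1S,5R,6S)-1-formyl-5-(2-naphthylmethoxy)cyclohex-3-ene-1,6-diyl dibenzoate | O=C[C@]1(OC(=O)c2ccccc2)CC=C[C@@H](OCc2ccc3ccccc3c2)[C@@H]1OC(=O)c1ccccc1 | intermediate
21 | (1R,5R,6S)-1-(hydroxymethyl)-5-(2-naphthylmethoxy)cyclohex-3-ene-1,6-diyl dibenzoate | OC[C@]1(OC(=O)c2ccccc2)CC=C[C@@H](OCc2ccc3ccccc3c2)[C@@H]1OC(=O)c1ccccc1 | intermediate
22 | [(1R,5R,6S)-6-(benzoyloxy)-1-hydroxy-5-(2-naphthylmethoxy)cyclohex-3-en-1-yl]methyl benzoate | O=C(OC[C@]1(O)CC=C[C@@H](OCc2ccc3ccccc3c2)[C@@H]1OC(=O)c1ccccc1)c1ccccc1 | intermediate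
23 | [(1S,5R,6S)-6-(benzoyloxy)-1,2-dihydroxy-5-(2-naphthylmethoxy)cyclohex-3-en-1-yl]methyl benzoate (C2 epimers) | O=C(OC[C@]1(O)C(O)C=C[C@@H](OCc2ccc3ccccc3c2)[C@@H]1OC(=O)c1ccccc1)c1ccccc1 | intermediate
24 | [(1R,5R,6S)-6-(benzoyloxy)-1-hydroxy-5-(2-naphthylmethoxy)-2-oxocyclohex-3-en-1-yl]methyl benzoate | O=C(OC[C@]1(O)C(=O)C=C[C@@H](OCc2ccc3ccccc3c2)[C@@H]1OC(=O)c1ccccc1)c1ccccc1 | intermediate
25 | [(1R,5R,6S)-6-(benzoyloxy)-1,5-dihydroxy-2-oxocyclohex-3-en-1-yl]methyl benzoate (CNP0212960.1) | O=C(OC[C@]1(O)C(=O)C=C[C@@H](O)[C@@H]1OC(=O)c1ccccc1)c1ccccc1 | target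

**Step count and risks**

Total step count: 15. Longest linear sequence: 15 steps (1 → 25).

Steps most likely to fail:

1. Step 11. At the temperature the neutral rearrangement needs, the allylic benzoate on C6 may undergo its own 1,3-acyloxy shift or benzoic acid may be lost, so that the pyran is consumed before the C1–C2 bond forms. The fallback is an Ireland–Claisen ring contraction that sets out from lactone 13 and returns to the route at 22. LiN(SiMe3)2 with Me3SiCl/Et3N present in THF at −78 °C would give the O-trimethylsilyl ketene acetal of lactone 13 F1; the cis-fused acetonide holds the β C–O bond out of alignment with the enolate and the in-situ silylation limits β-elimination. Warming in toluene to 80–110 °C should effect the [3,3] shift over the same vinyl-bearing face, and mild hydrolysis of the silyl ester would give the acetonide-bridged 1,6-dihydroxy-5-(2-naphthylmethoxy)cyclohex-3-ene-1-carboxylic acid F2. LiAlH4 would reduce it to the acetonide-bridged hydroxymethyl compound F3, AcOH/H2O would free 1-(hydroxymethyl)-5-(2-naphthylmethoxy)cyclohex-3-ene-1,6-diol F4, and BzCl (2 equiv) in pyridine at low temperature would acylate the primary and the secondary hydroxyl but not the tertiary one, giving 22.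

2. Step 13. The ene reaction of SeO2 with the cis-disubstituted ring alkene may be sluggish at the neopentyl-type C2 methylene, with over-oxidation or leakage to the C5 side. The fallback changes the O5 group so that a radical C–H oxidation can take the methylene straight to the enone; it sets out from 22 and returns at the target 25. DDQ would remove the NAP group to give [(1R,5R,6S)-6-(benzoyloxy)-1,5-dihydroxycyclohex-3-en-1-yl]methyl benzoate F5, and t-BuMe2SiCl/imidazole would silylate the secondary allylic hydroxyl only, giving its 5-O-tert-butyldimethylsilyl ether F6. Allylic oxidation with Rh2(cap)4 (dirhodium tetrakis(caprolactamate))/t-BuOOH, or with CrO3/3,5-dimethylpyrazole, now free of benzylic C–H bonds, would give the silyl-protected enone F7, and HF·pyridine would release 25.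

3. Step 5. Facial selectivity may be poor if Felkin-type attack competes with the magnesium chelate, giving the C3 epimer that would lead to the wrong C1 configuration. The fallback sets the carbinol by reagent-controlled reduction; it sets out from 11 obtained as a mixture with its C3 epimer and returns to stereopure 11. t-BuPh2SiCl/imidazole would protect the primary hydroxyl to give the 7-O-silyl ether of the epimer mixture F8, Dess–Martin oxidation would converge both epimers on the vinyl ketone F9, and Corey–Bakshi–Shibata reduction with the oxazaborolidine enantiomer matched to the 3S carbinol would give the 7-O-silyl ether of 11 F10. Bu4NF would then return 11.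

**Further compounds**

F1 | step 11 | O-trimethylsilyl ketene acetal of lactone 13 | C=C[C@@H]1OC(O[Si](C)(C)C)=C2OC(C)(C)O[C@H]2[C@@H]1OCc1ccc2ccccc2c1
F2 | step 11 | 1,6-O-isopropylidene-1,6-dihydroxy-5-(2-naphthylmethoxy)cyclohex-3-ene-1-carboxylic acid (C1, C5, C6 as in 22) | OC(=O)[C@]12CC=C[C@@H](OCc3ccc4ccccc4c3)[C@@H]1OC(C)(C)O2
F3 | step 11 | [1,6-O-isopropylidene-1,6-dihydroxy-5-(2-naphthylmethoxy)cyclohex-3-en-1-yl]methanol | OC[C@]12CC=C[C@@H](OCc3ccc4ccccc4c3)[C@@H]1OC(C)(C)O2
F4 | step 11 | 1-(hydroxymethyl)-5-(2-naphthylmethoxy)cyclohex-3-ene-1,6-diol (C1, C5, C6 as in 22) | OC[C@]1(O)CC=C[C@@H](OCc2ccc3ccccc3c2)[C@@H]1O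
F5 | step 13 | [(1R,5R,6S)-6-(benzoyloxy)-1,5-dihydroxycyclohex-3-en-1-yl]methyl benzoate | O=C(OC[C@]1(O)CC=C[C@@H](O)[C@@H]1OC(=O)c1ccccc1)c1ccccc1
F6 | step 13 | [(1R,5R,6S)-6-(benzoyloxy)-5-(tert-butyldimethylsilyloxy)-1-hydroxycyclohex-3-en-1-yl]methyl benzoate | O=C(OC[C@]1(O)CC=C[C@@H](O[Si](C)(C)C(C)(C)C)[C@@H]1OC(=O)c1ccccc1)c1ccccc1
F7 | step 13 | [(1R,5R,6S)-6-(benzoyloxy)-5-(tert-butyldimethylsilyloxy)-1-hydroxy-2-oxocyclohex-3-en-1-yl]methyl benzoate | O=C(OC[C@]1(O)C(=O)C=C[C@@H](O[Si](C)(C)C(C)(C)C)[C@@H]1OC(=O)c1ccccc1)c1ccccc1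
F8 | step 5 | 7-O-(tert-butyldiphenylsilyl) ether of 11 and its C3 epimer | C=CC(O)[C@@H](OCc1ccc2ccccc2c1)[C@@H]1OC(C)(C)O[C@@H]1CO[Si](c1ccccc1)(c1ccccc1)C(C)(C)C
F9 | step 5 | 7-O-(tert-butyldiphenylsilyl)-1,2-dideoxy-5,6-O-isopropylidene-4-O-(2-naphthylmethyl)-D-arabino-hept-1-en-3-ulose | C=CC(=O)[C@@H](OCc1ccc2ccccc2c1)[C@@H]1OC(C)(C)O[C@@H]1CO[Si](c1ccccc1)(c1ccccc1)C(C)(C)C
F10 | step 5 | 7-O-(tert-butyldiphenylsilyl) ether of 11 | C=C[C@H](O)[C@@H](OCc1ccc2ccccc2c1)[C@@H]1OC(C)(C)O[C@@H]1CO[Si](c1ccccc1)(c1ccccc1)C(C)(C)C
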